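The cyclohexanone ring is cut at C5–C6 and the C5 oxygen is tied to C7, the first side-chain carbon raised to the acid level, because the C5–OH and the C6–C7 bond are cis and 1,3-related: a cis-fused β-lactone in disguise. One isothiourea-catalysed aldol-lactonisation of an acyclic keto acid (C7 acid, C6 methylene, C1 gem-dimethyl, C2 as dioxolane, C5 methyl ketone) closes the six-membered carbocycle and the four-membered lactone, forms C5–C6 and O–C7 and sets both ring stereocentres. The lactone is then reduced, C7 becomes a sulfone, a Julia–Kocienski coupling with a citramalate-derived C8–C11 aldehyde brings in C9, and umbelliferone is attached last.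

Key step: step 6

Remarks
- Locants follow the target: ring C1 (CMe2), C2 (C=O), C3, C4, C5 (C(OH)Me), C6 (CH); chain C7, C8, C9 (C(OH)Me), C10, C11 (CH2O–aryl). The target is (5S,6R,9R) in these locants.
- Assumption on the sense of induction in step 6: the usual model for isothiourea-bound Z-enolates (enolate oxygen syn to sulfur, attack anti to the C2 phenyl group) points to the (R)-catalyst for the (1R,6S) lactone. If the first run shows the opposite sense, the (S)-catalyst is used with no other change.
- The C5 hydroxyl is silylated only after the C7 hydroxyl has been converted, since the primary alcohol would otherwise react first.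

Step 1
Reactants: 1 2,2-dimethylsuccinic anhydride
Product: 2 4-methoxy-2,2-dimethyl-4-oxobutanoic acid
Conditions: MeOH, reflux
Reagents that add atoms: methanol, CO
Why: Alcoholysis of a cyclic anhydride, in which methanol should attack the carbonyl remote from the gem-dimethyl group, so that the ester ends on the CH2 arm (future C6–C7) and the free acid on the quaternary carbon (future C2).

Step 2
Reactants: 2 4-methoxy-2,2-dimethyl-4-oxobutanoic acid; 3 but-3-en-1-ylmagnesium bromide (commercial THF solution)
Product: 5 methyl 3,3-dimethyl-4-oxooct-7-enoate, via acid chloride 4 (not isolated)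
Conditions: (COCl)2, DMF (cat.), CH2Cl2, 0 °C to rt; evaporate; then 3, CuI (5 mol%), THF, −78 to −40 °C
Reagents that add atoms: none
Why: Acid chloride formation followed by copper-catalysed acylation of a Grignard reagent, which stops at the ketone because the acyl chloride reacts far faster than the ketone or the methyl ester at low temperature, and the acid chloride has no α-hydrogen from which a ketene could form.

Step 3
Reactants: 5 methyl 3,3-dimethyl-4-oxooct-7-enoate
Product: 6 methyl 3-[2-(but-3-en-1-yl)-1,3-dioxolan-2-yl]-3-methylbutanoate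
Conditions: (TMSOCH2)2 (2 equiv), TMSOTf (5 mol%), CH2Cl2, −78 °C to rt
Reagents that add atoms: 1,2-bis(trimethylsilyloxy)ethane, C[Si](C)(C)OCCO[Si](C)(C)C
Why: Silyl-triflate-catalysed ketalisation with the bis-silyl ether of ethylene glycol, driven by formation of hexamethyldisiloxane and run under aprotic conditions that leave the methyl ester and the terminal alkene untouched.

Step 4
Reactants: 6 methyl 3-[2-(but-3-en-1-yl)-1,3-dioxolan-2-yl]-3-methylbutanoate
Product: 7 methyl 3-methyl-3-[2-(3-oxobutyl)-1,3-dioxolan-2-yl]butanoate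
Conditions: PdCl2 (10 mol%), Cu(OAc)2·H2O (20 mol%), O2 (1 atm), DMA/H2O 7:1, rt
Reagents that add atoms: water, O
Why: Tsuji–Wacker oxidation, in which Markovnikov hydroxypalladation of the terminal alkene and β-hydride elimination give the methyl ketone, with O2 as terminal oxidant and Cu(OAc)2 as a reoxidant that keeps the medium near neutral so that the dioxolane should survive.

Step 5
Reactants: 7 methyl 3-methyl-3-[2-(3-oxobutyl)-1,3-dioxolan-2-yl]butanoate
Product: 8 3-methyl-3-[2-(3-oxobutyl)-1,3-dioxolan-2-yl]butanoic acid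
Conditions: LiOH·H2O (3 equiv), THF/MeOH/H2O, rt to 40 °C; then cold 0.5 M HCl to pH 5, extraction, i-Pr2NEt (1 equiv) added to the extract
Reagents that add atoms: lithium hydroxide (hydroxide oxygen), [Li+].[OH-]
Why: Saponification of the methyl ester, after which the acid is protonated only to pH 5 in the cold and kept as its i-Pr2NEt salt, because a free carboxylic acid 1,4 to a ketal and helped by the gem-dimethyl group could catalyse its own deketalisation.

Step 6
Reactants: 8 3-methyl-3-[2-(3-oxobutyl)-1,3-dioxolan-2-yl]butanoic acid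
Product: 13 (1R,6S)-2,2,6-trimethylspiro[7-oxabicyclo[4.2.0]octane-3,2'-[1,3]dioxolan]-8-one (cis-fused β-lactone), via mixed anhydride 9 (not isolated), via acyl ammonium ion 10 (not isolated), via ammonium enolate 11 (not isolated), via aldolate 12 (not isolated)
Conditions: (R)-homobenzotetramisole [(R)-HBTM, (R)-2-phenyl-3,4-dihydro-2H-benzo[4,5]thiazolo[3,2-a]pyrimidine] (20 mol%), TsCl (1.25 equiv), LiCl (1 equiv), i-Pr2NEt (4 equiv), CH2Cl2, rt, slow addition of 8
Reagents that add atoms: none
Why: TsCl converts the carboxylate of 8 into mixed anhydride 9, which acylates the isothiourea nitrogen to give acyl ammonium 10; i-Pr2NEt removes a C6 proton to form the Z-configured ammonium enolate 11, whose carbon adds to the LiCl-activated C5 ketone to give aldolate 12, and the tertiary alkoxide then attacks the acyl ammonium carbon C7 to release the catalyst and lactone 13. This is the nucleophile-catalysed aldol-lactonisation of keto acids with chiral isothioureas, whose closest relatives are the bis-cyclisations of oxo acids to cyclopentane- and cyclohexane-fused β-lactones. The carbocycle closes in a 6-(enolexo)-exo-trig mode (C6 onto C5) and the lactone in a 4-exo-trig mode (O onto C7). The configuration at C6 is set by the catalyst, whose C2 phenyl group shields one face of the planar enolate, and that at C5 follows from it, since a four-membered lactone can only span cis positions of the cyclohexane and a trans aldolate can only revert by retro-aldol. The step needs one enolate and one acceptor: C6 is the only enolisable position of the acyl ammonium, the C2 carbonyl is masked as the dioxolane so that neither an enol lactone nor a second aldol is open, and the C1 gem-dimethyl and C2 ketal groups fold the chain towards ring closure. Slow addition of 8 keeps the concentration of activated acid low and so disfavours intermolecular acylation.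

Step 7
Reactants: 13 cis-fused β-lactone
Product: 14 (7S,8S)-7-(hydroxymethyl)-6,6,8-trimethyl-1,4-dioxaspiro[4.5]decan-8-ol
Conditions: LiAlH4 (1.5 equiv), THF, 0 °C
Reagents that add atoms: none
Why: Hydride reduction of a β-lactone at the acyl carbon (acyl–oxygen cleavage) gives the 1,3-diol with both stereocentres untouched, since neither the C5–O bond nor the C6–H bond is involved.

Step 8
Reactants: 14 (7S,8S)-7-(hydroxymethyl)-6,6,8-trimethyl-1,4-dioxaspiro[4.5]decan-8-ol
Product: 15 (7R,8S)-6,6,8-trimethyl-7-{[(1-phenyl-1H-tetrazol-5-yl)sulfanyl]methyl}-1,4-dioxaspiro[4.5]decan-8-ol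
Conditions: 1-phenyl-1H-tetrazole-5-thiol, PPh3, DIAD, THF, 0 °C to rt
Reagents that add atoms: 1-phenyl-1H-tetrazole-5-thiol, Sc1nnnn1-c1ccccc1
Why: Mitsunobu thioetherification, in which only the primary C7 hydroxyl forms an alkoxyphosphonium ion that the acidic thiol can displace, the tertiary C5 hydroxyl being inert.

Step 9
Reactants: 15 hydroxy sulfide
Product: 16 (7R,8S)-6,6,8-trimethyl-7-{[(1-phenyl-1H-tetrazol-5-yl)sulfonyl]methyl}-1,4-dioxaspiro[4.5]decan-8-ol
Conditions: (NH4)6Mo7O24·4H2O (10 mol%), 30% aq. H2O2, EtOH, 0 °C to rt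
Reagents that add atoms: hydrogen peroxide, OO
Why: Molybdate-catalysed peroxide oxidation of the sulfide to the sulfone, the standard step before a Julia–Kocienski olefination, which tolerates the tertiary alcohol and the dioxolane.

Step 10
Reactants: 16 hydroxy sulfone
Product: 17 triethyl{[(7R,8S)-6,6,8-trimethyl-7-{[(1-phenyl-1H-tetrazol-5-yl)sulfonyl]methyl}-1,4-dioxaspiro[4.5]decan-8-yl]oxy}silane
Conditions: TESOTf (1.5 equiv), 2,6-lutidine (3 equiv), CH2Cl2, −78 to 0 °C
Reagents that add atoms: triethylsilyl trifluoromethanesulfonate, CC[Si](CC)(CC)OS(=O)(=O)C(F)(F)F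
Why: Silylation of a hindered tertiary alcohol with a silyl triflate, which removes the C5 alkoxide that could otherwise attack the tetrazole ring in a Smiles-type transfer during step 16.

Step 11
Reactants: 18 (S)-citramalic acid [(S)-2-hydroxy-2-methylbutanedioic acid]
Product: 19 2-[(4S)-2,2,4-trimethyl-5-oxo-1,3-dioxolan-4-yl]acetic acid
Conditions: 2,2-dimethoxypropane, TsOH·H2O (cat.), rt
Reagents that add atoms: 2,2-dimethoxypropane, COC(C)(C)OC
Why: Acetalisation of an α-hydroxy acid to a 1,3-dioxolan-4-one, which ties the C8 carboxyl and the C9 hydroxyl into a five-membered ring, leaves the C11 carboxyl free and does not touch the stereocentre.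

Step 12
Reactants: 19 dioxolanone acid
Product: 21 (S)-3-hydroxy-3-methyloxolan-2-one, via hydroxyethyl dioxolanone 20 (not isolated)
Conditions: BH3·SMe2 (1.2 equiv), THF, 0 °C to rt; MeOH; evaporate; TsOH·H2O (cat.), CH2Cl2, rt
Reagents that add atoms: none
Why: Chemoselective borane reduction of the free carboxylic acid in the presence of the ester-like dioxolanone, followed by acid-catalysed translactonisation to the five-membered lactone with loss of acetone.

Step 13
Reactants: 21 (S)-3-hydroxy-3-methyloxolan-2-one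
Product: 22 (S)-2,4-dihydroxy-N-methoxy-N,2-dimethylbutanamide
Conditions: MeNHOMe·HCl (3 equiv), AlMe3 (3 equiv), CH2Cl2, 0 °C to rt; aq. KNaC4H4O6 (potassium sodium tartrate) work-up; crude used at once
Reagents that add atoms: N,O-dimethylhydroxylamine hydrochloride, CNOC.Cl
Why: Aminolysis of a lactone with the aluminium amide of N,O-dimethylhydroxylamine (Weinreb amide formation), which opens the ring and leaves C8 at an oxidation level that can be reduced cleanly to the aldehyde.

Step 14
Reactants: 22 dihydroxy Weinreb amide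
Product: 23 (S)-N-methoxy-N,2-dimethyl-2,4-bis(triethylsilyloxy)butanamide
Conditions: TESOTf (2.5 equiv), 2,6-lutidine (4 equiv), CH2Cl2, −78 to 0 °C
Reagents that add atoms: triethylsilyl trifluoromethanesulfonate, CC[Si](CC)(CC)OS(=O)(=O)C(F)(F)F
Why: Bis-silylation with a silyl triflate under basic conditions protects the primary and the tertiary hydroxyl in one operation and removes the free γ-hydroxyl before it can relactonise.

Step 15
Reactants: 23 bis-silyl Weinreb amide
Product: 24 (S)-2-methyl-2,4-bis(triethylsilyloxy)butanal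
Conditions: i-Bu2AlH (1.5 equiv), THF, −78 °C; aq. KNaC4H4O6 work-up
Reagents that add atoms: none
Why: Weinreb amide reduction, in which the chelated tetrahedral aluminium intermediate holds the aldehyde oxidation level until work-up, and the aldehyde has no α-hydrogen, so the C9 centre cannot epimerise.

Step 16
Reactants: 17 silylated phenyltetrazolyl sulfone; 24 (S)-2-methyl-2,4-bis(triethylsilyloxy)butanal
Product: 25 (7R,8S)-6,6,8-trimethyl-7-[(1E,3S)-3-methyl-3,5-bis(triethylsilyloxy)pent-1-en-1-yl]-8-(triethylsilyloxy)-1,4-dioxaspiro[4.5]decane (E drawn; the Z isomer is equally useful)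
Conditions: KN(SiMe3)2 (1.2 equiv) added to 17 and 24 (1.3 equiv), THF, −78 °C to rt
Reagents that add atoms: none
Why: Julia–Kocienski olefination (addition of the metallated sulfone to the aldehyde, Smiles rearrangement, loss of SO2 and phenyltetrazolone) forms C7=C8; the base is added to both partners together because the aldehyde is non-enolisable, and the alkene geometry is irrelevant since it is hydrogenated next.

Step 17
Reactants: 25 alkene
Product: 26 (7R,8S)-6,6,8-trimethyl-7-[(3R)-3-methyl-3,5-bis(triethylsilyloxy)pentyl]-8-(triethylsilyloxy)-1,4-dioxaspiro[4.5]decane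
Conditions: H2 (1 atm), 5% Pt/C, EtOAc, rt
Reagents that add atoms: none
Why: Heterogeneous hydrogenation of the disubstituted alkene, with platinum in a non-protic solvent chosen to avoid hydrogenolysis of the allylic C9–O bond and solvolysis of the silyl ethers; no stereocentre is created.

Step 18
Reactants: 26 saturated tris-silyl ether ketal
Product: 27 (3R,4S)-3-[(3R)-3,5-dihydroxy-3-methylpentyl]-4-hydroxy-2,2,4-trimethylcyclohexan-1-one
Conditions: 1 M aq. HCl/THF 1:3, rt
Reagents that add atoms: water, O
Why: Acid hydrolysis removes the three triethylsilyl ethers and the dioxolane in one operation, and since neither tertiary alcohol is β to a carbonyl group, elimination is not expected under these mild conditions.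

Step 19
Reactants: 27 keto triol; 28 umbelliferone (7-hydroxy-2H-chromen-2-one)
Product: 29 7-{[(3R)-3-hydroxy-5-[(1R,6S)-6-hydroxy-2,2,6-trimethyl-3-oxocyclohexyl]-3-methylpentyl]oxy}-2H-chromen-2-one (target)
Conditions: PPh3 (1.5 equiv), DIAD (1.5 equiv), THF, 0 °C to rt
Reagents that add atoms: none
Why: Mitsunobu etherification of a phenol, in which only the primary C11 hydroxyl is activated, the two tertiary alcohols and the ketone are inert, and no stereocentre is involved.

Compound list
1 | 2,2-dimethylsuccinic anhydride (3,3-dimethyloxolane-2,5-dione) | CC1(C)CC(=O)OC1=O | starting material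
2 | 4-methoxy-2,2-dimethyl-4-oxobutanoic acid | COC(=O)CC(C)(C)C(O)=O | intermediate
3 | but-3-en-1-ylmagnesium bromide | C=CCC[Mg]Br | starting material
4 | methyl 4-chloro-3,3-dimethyl-4-oxobutanoate (acid chloride, not isolated) | COC(=O)CC(C)(C)C(Cl)=O | intermediate
5 | methyl 3,3-dimethyl-4-oxooct-7-enoate | COC(=O)CC(C)(C)C(=O)CCC=C | intermediate
6 | methyl 3-[2-(but-3-en-1-yl)-1,3-dioxolan-2-yl]-3-methylbutanoate | COC(=O)CC(C)(C)C1(CCC=C)OCCO1 | intermediate
7 | methyl 3-methyl-3-[2-(3-oxobutyl)-1,3-dioxolan-2-yl]butanoate | COC(=O)CC(C)(C)C1(CCC(C)=O)OCCO1 | intermediate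
8 | 3-methyl-3-[2-(3-oxobutyl)-1,3-dioxolan-2-yl]butanoic acid (key-step precursor) | CC(=O)CCC1(OCCO1)C(C)(C)CC(O)=O | intermediate
9 | mixed anhydride of 8 with 4-methylbenzenesulfonic acid (not isolated) | CC(=O)CCC1(OCCO1)C(C)(C)CC(=O)OS(=O)(=O)c1ccc(C)cc1 | intermediate
10 | C7 acyl ammonium ion of 8 on (R)-HBTM (not isolated) | CC(=O)CCC1(OCCO1)C(C)(C)CC(=O)[N+]1=C2Sc3ccccc3N2CC[C@@H]1c1ccccc1 | intermediate
11 | C6 ammonium enolate, Z, zwitterion (not isolated) | CC(=O)CCC1(OCCO1)C(C)(C)/C=C(\[O-])[N+]1=C2Sc3ccccc3N2CC[C@@H]1c1ccccc1 | intermediate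
12 | cyclised C5 alkoxide still acylating the catalyst at C7, zwitterion (not isolated) | CC1(C)C2(OCCO2)CC[C@](C)([O-])[C@@H]1C(=O)[N+]1=C2Sc3ccccc3N2CC[C@@H]1c1ccccc1 | intermediate
13 | (1R,6S)-2,2,6-trimethylspiro[7-oxabicyclo[4.2.0]octane-3,2'-[1,3]dioxolan]-8-one (cis-fused β-lactone, key-step product) | CC1(C)C2(OCCO2)CC[C@]3(C)OC(=O)[C@H]13 | intermediate
14 | (7S,8S)-7-(hydroxymethyl)-6,6,8-trimethyl-1,4-dioxaspiro[4.5]decan-8-ol | CC1(C)C2(OCCO2)CC[C@](C)(O)[C@@H]1CO | intermediate
15 | (7R,8S)-6,6,8-trimethyl-7-{[(1-phenyl-1H-tetrazol-5-yl)sulfanyl]methyl}-1,4-dioxaspiro[4.5]decan-8-ol | CC1(C)C2(OCCO2)CC[C@](C)(O)[C@@H]1CSc1nnnn1-c1ccccc1 | intermediate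
16 | (7R,8S)-6,6,8-trimethyl-7-{[(1-phenyl-1H-tetrazol-5-yl)sulfonyl]methyl}-1,4-dioxaspiro[4.5]decan-8-ol | CC1(C)C2(OCCO2)CC[C@](C)(O)[C@@H]1CS(=O)(=O)c1nnnn1-c1ccccc1 | intermediate
17 | triethylsilyl ether of 16 at the tertiary hydroxyl, (7R,8S) | CC1(C)C2(OCCO2)CC[C@](C)(O[Si](CC)(CC)CC)[C@@H]1CS(=O)(=O)c1nnnn1-c1ccccc1 | intermediate
18 | (S)-citramalic acid | OC(=O)[C@@](C)(O)CC(O)=O | starting material
19 | 2-[(4S)-2,2,4-trimethyl-5-oxo-1,3-dioxolan-4-yl]acetic acid | CC1(C)OC(=O)[C@](C)(CC(O)=O)O1 | intermediate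
20 | (5S)-5-(2-hydroxyethyl)-2,2,5-trimethyl-1,3-dioxolan-4-one (not isolated) | CC1(C)OC(=O)[C@](C)(CCO)O1 | intermediate
21 | (S)-3-hydroxy-3-methyloxolan-2-one | O=C1[C@@](C)(O)CCO1 | intermediate
22 | (S)-2,4-dihydroxy-N-methoxy-N,2-dimethylbutanamide | CON(C)C(=O)[C@@](C)(O)CCO | intermediate
23 | (S)-N-methoxy-N,2-dimethyl-2,4-bis(triethylsilyloxy)butanamide | CON(C)C(=O)[C@@](C)(O[Si](CC)(CC)CC)CCO[Si](CC)(CC)CC | intermediate
24 | (S)-2-methyl-2,4-bis(triethylsilyloxy)butanal | O=C[C@@](C)(O[Si](CC)(CC)CC)CCO[Si](CC)(CC)CC | intermediate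
25 | (7R,8S)-6,6,8-trimethyl-7-[(1E,3S)-3-methyl-3,5-bis(triethylsilyloxy)pent-1-en-1-yl]-8-(triethylsilyloxy)-1,4-dioxaspiro[4.5]decane | CC1(C)C2(OCCO2)CC[C@](C)(O[Si](CC)(CC)CC)[C@@H]1/C=C/[C@@](C)(O[Si](CC)(CC)CC)CCO[Si](CC)(CC)CC | intermediate
26 | (7R,8S)-6,6,8-trimethyl-7-[(3R)-3-methyl-3,5-bis(triethylsilyloxy)pentyl]-8-(triethylsilyloxy)-1,4-dioxaspiro[4.5]decane | CC1(C)C2(OCCO2)CC[C@](C)(O[Si](CC)(CC)CC)[C@@H]1CC[C@@](C)(O[Si](CC)(CC)CC)CCO[Si](CC)(CC)CC | intermediate
27 | (3R,4S)-3-[(3R)-3,5-dihydroxy-3-methylpentyl]-4-hydroxy-2,2,4-trimethylcyclohexan-1-one | CC1(C)C(=O)CC[C@](C)(O)[C@@H]1CC[C@@](C)(O)CCO | intermediate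
28 | umbelliferone (7-hydroxy-2H-chromen-2-one) | Oc1ccc2ccc(=O)oc2c1 | starting material
29 | 7-{[(3R)-3-hydroxy-5-[(1R,6S)-6-hydroxy-2,2,6-trimethyl-3-oxocyclohexyl]-3-methylpentyl]oxy}-2H-chromen-2-one | CC1(C)C(=O)CC[C@](C)(O)[C@@H]1CC[C@@](C)(O)CCOc1ccc2ccc(=O)oc2c1 | target

Total step count: 19 (steps 1–10 ring fragment, steps 11–15 side-chain aldehyde, steps 16–19 coupling and endgame).
Longest linear sequence: 14 steps (steps 1–10, then 16–19).

Steps most likely to fail

Step 6. The catalyst may discriminate poorly between the enolate faces, or acyl transfer to the hindered isothiourea may be too slow, so that the activated acid is consumed by intermolecular acylation. In that case acid 8 would be cyclised without asymmetric induction, with stoichiometric 4-pyrrolidinopyridine, 2-bromo-1-propylpyridinium triflate and i-Pr2NEt in CH2Cl2, to the racemic cis-fused β-lactone F1. LiAlH4 in THF would give the racemic diol F2. Its primary hydroxyl would be esterified with (R)-2-methoxy-2-phenylacetic acid (EDC·HCl, DMAP, CH2Cl2, 0 °C) to the (R)-O-methylmandelate of the (7S,8S) diol F3 and the (R)-O-methylmandelate of the (7R,8R) diol F4. After chromatographic separation, K2CO3 in MeOH would release 14 from F3, and the route is rejoined at step 8.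

Step 16. The metallated phenyltetrazolyl sulfone, flanked by two quaternary carbons, may decompose by attack on the tetrazole of a second molecule before it adds to the hindered aldehyde. The olefination would then be run stepwise with a phenyl sulfone, starting from 14. PhSSPh and n-Bu3P in THF would give the phenyl sulfide F5, (NH4)6Mo7O24·4H2O with H2O2 the phenyl sulfone F6, and TESOTf with 2,6-lutidine the triethylsilyl ether F7. Lithiation (n-BuLi, THF, −78 °C), addition to 24 and trapping with Ac2O would give the β-acetoxy sulfone F8 as a mixture of diastereomers. Reductive elimination with samarium diiodide (SmI2, THF/DMPU, −78 °C) would give alkene 25, and the route is rejoined at step 17.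

Step 4. The dioxolane may be lost to acid generated in the palladium cycle, or attack at the terminal carbon may give aldehyde. The alkene of 6 would then be hydrated under radical conditions (Co(acac)2 cat., PhSiH3, O2, i-PrOH, rt) to the secondary alcohol F9, which Dess–Martin periodinane (NaHCO3, CH2Cl2) would oxidise to 7, where the route is rejoined at step 5.

Further compounds
F1 | step 6 | racemic cis-fused β-lactone (13 and its enantiomer) | CC1(C)C2(OCCO2)CC[C@]3(C)OC(=O)[C@H]13.CC1(C)C2(OCCO2)CC[C@@]3(C)OC(=O)[C@@H]13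
F2 | step 6 | racemic diol (14 and its enantiomer) | CC1(C)C2(OCCO2)CC[C@](C)(O)[C@@H]1CO.CC1(C)C2(OCCO2)CC[C@@](C)(O)[C@H]1CO
F3 | step 6 | [(7S,8S)-8-hydroxy-6,6,8-trimethyl-1,4-dioxaspiro[4.5]decan-7-yl]methyl (R)-2-methoxy-2-phenylacetate | CC1(C)C2(OCCO2)CC[C@](C)(O)[C@@H]1COC(=O)[C@H](OC)c1ccccc1
F4 | step 6 | [(7R,8R)-8-hydroxy-6,6,8-trimethyl-1,4-dioxaspiro[4.5]decan-7-yl]methyl (R)-2-methoxy-2-phenylacetate | CC1(C)C2(OCCO2)CC[C@@](C)(O)[C@H]1COC(=O)[C@H](OC)c1ccccc1
F5 | step 16 | (7R,8S)-6,6,8-trimethyl-7-[(phenylsulfanyl)methyl]-1,4-dioxaspiro[4.5]decan-8-ol | CC1(C)C2(OCCO2)CC[C@](C)(O)[C@@H]1CSc1ccccc1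
F6 | step 16 | (7R,8S)-6,6,8-trimethyl-7-[(phenylsulfonyl)methyl]-1,4-dioxaspiro[4.5]decan-8-ol | CC1(C)C2(OCCO2)CC[C@](C)(O)[C@@H]1CS(=O)(=O)c1ccccc1
F7 | step 16 | triethylsilyl ether of F6 at the tertiary hydroxyl | CC1(C)C2(OCCO2)CC[C@](C)(O[Si](CC)(CC)CC)[C@@H]1CS(=O)(=O)c1ccccc1
F8 | step 16 | β-acetoxy sulfone from F7 and 24 (C7 and C8 as a mixture) | CC1(C)C2(OCCO2)CC[C@](C)(O[Si](CC)(CC)CC)[C@@H]1C(C(OC(C)=O)[C@@](C)(O[Si](CC)(CC)CC)CCO[Si](CC)(CC)CC)S(=O)(=O)c1ccccc1
F9 | step 4 | methyl 3-[2-(3-hydroxybutyl)-1,3-dioxolan-2-yl]-3-methylbutanoate (carbinol centre racemic) | COC(=O)CC(C)(C)C1(CCC(C)O)OCCO1
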